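Chain numbering: C1 is the methyl on the CHCl carbon, C13 the CH2 on the inner furan (ring A). Cutting C8–C9 and C13–ring A (two Negishi couplings) and C3–C4 exposes C4–C8 as a 3-methylglutarate: C6 bears the methyl and is flanked by the C5 and C7 methylenes, which lead to the C4 carbonyl and to allylic C8. Pig liver esterase hydrolyses one enantiotopic ester of the acyclic, prochiral dimethyl 3-methylpentanedioate, which in one operation sets C6 and distinguishes C4 (ester) from C8 (acid); no ring is involved. The C2/C3 chlorohydrin is installed last by hydroxyl-directed epoxidation, titanium-directed chloride opening at the alcohol level and oxidation at C4.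

Key step: step 1

Remark: the esterase is taken to cleave the pro-S ester (R half-ester 2); were the antipode obtained, the acid arm would be carried on as C4 and the ester arm as C8.
Remark: 5-bromopent-1-yne and 1-propynylmagnesium bromide (THF solution) are taken as commercial.
Remark: the chlorohydrin is not made by chloride opening of a cis-α,β-epoxy ketone, because halide is expected to enter α to the ketone (C3) there; chloride is therefore introduced at the epoxy-alcohol stage.

Step 1
Reactants: 1 dimethyl 3-methylpentanedioate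
Product: 2 (3R)-5-methoxy-3-methyl-5-oxopentanoic acid
Conditions: pig liver esterase, phosphate buffer pH 7/MeOH 4:1, −10 °C, pH-stat (1 M NaOH); then HCl to pH 2
Reagents that add atoms: water, O
Why: The active-site serine is acylated by one ester carbonyl, methanol leaves, and water cleaves the acyl-enzyme to release the half-ester, which is the established esterase desymmetrisation of prochiral 3-substituted glutarate diesters. No ring is closed and no C–C bond is formed. The new stereocentre (C3 of 2, C6 of the target) is controlled only by the chiral active site, which should accept the pro-S ester arm when the 3-substituent is as small as methyl and so leave the R half-ester. The step needs enantiotopic-group selectivity, supplied by the enzyme pocket and sharpened by methanol cosolvent and low temperature, and mono-hydrolysis, secured because the carboxylate product is a poor substrate. Enantiopurity can be raised further by crystallising a salt of 2 with a chiral amine such as 1-phenylethylamine. In 2 the free acid is the future C8 and the surviving ester the future C4, so both chain ends are differentiated without protecting groups.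

Step 2
Reactants: 2 (3R)-5-methoxy-3-methyl-5-oxopentanoic acid
Product: 3 methyl (3R)-5-hydroxy-3-methylpentanoate
Conditions: BH3·SMe2, THF, −10 → 0 °C; MeOH quench
Reagents that add atoms: none
Why: Chemoselective borane reduction, in which the carboxylic acid reacts through an acyloxyborane far faster than the ester, so only the C8 acid becomes the alcohol and the non-enolisable stereocentre is untouched.

Step 3
Reactants: 3 methyl (3R)-5-hydroxy-3-methylpentanoate
Product: 4 methyl (3S)-5-iodo-3-methylpentanoate
Conditions: I2, PPh3, imidazole, CH2Cl2, 0 °C → rt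
Reagents that add atoms: iodine, II
Why: Appel-type iodination of the primary alcohol through its alkoxyphosphonium salt is fast and neutral, which also forestalls lactonisation of 3; the stereocentre is not involved and only its CIP label changes.

Step 4
Reactants: 5 5-bromopent-1-yne
Product: 7 (1E)-5-bromo-1-iodo-2-methylpent-1-ene, via alkenylalane 6 (not isolated)
Conditions: Me3Al, Cp2ZrCl2 (25 mol%), CH2Cl2, 0 °C → rt; then I2, THF, −30 → 0 °C
Reagents that add atoms: trimethylaluminium, C[Al](C)C; iodine, II
Why: Zirconium-catalysed syn carboalumination (Negishi) places methyl on the internal and aluminium on the terminal alkyne carbon on the same side, and iodinolysis of the C–Al bond with retention fixes the E alkene with methyl cis to iodine; the primary bromide is inert to both reagents.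

Step 5
Reactants: 4 methyl (3S)-5-iodo-3-methylpentanoate; 7 (1E)-5-bromo-1-iodo-2-methylpent-1-ene
Product: 9 methyl (3R,6E)-10-bromo-3,7-dimethyldec-6-enoate, via alkylzinc iodide 8 (not isolated)
Conditions: Zn dust, LiCl, THF, 25 °C; then 7, Pd(dppf)Cl2 (3 mol%), THF, 25 → 40 °C
Reagents that add atoms: none
Why: Zinc inserts into the primary C–I bond without touching the ester, and the Negishi sp3–sp2 coupling proceeds with retention of alkene geometry because oxidative addition to the alkenyl iodide is far faster than to the primary alkyl bromide.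

Step 6
Reactants: 10 4-bromofuran-2-carbaldehyde; 11 furan-3-ylboronic acid
Product: 12 (4-bromofuran-2-yl)(furan-3-yl)methanol (racemic)
Conditions: [Rh(OH)(cod)]2 (1.5 mol%), 1,4-dioxane/H2O 10:1, 50 °C
Reagents that add atoms: none
Why: Rhodium-catalysed 1,2-addition of an arylboronic acid to an aromatic aldehyde (transmetalation, carbonyl insertion, hydrolysis) leaves the furyl C–Br bond intact; the carbinol centre is racemic and is removed in the next step.

Step 7
Reactants: 12 (4-bromofuran-2-yl)(furan-3-yl)methanol
Product: 13 4-bromo-2-(furan-3-ylmethyl)furan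
Conditions: Et3SiH, CF3CO2H, CH2Cl2, −40 → 0 °C
Reagents that add atoms: none
Why: Ionic hydrogenation, in which acid ionises the doubly heteroaryl-stabilised carbinol and excess triethylsilane traps the cation as the methylene compound; cold, dilute conditions and the deactivating bromine on ring A should keep Friedel–Crafts oligomerisation behind hydride transfer.

Step 8
Reactants: 9 methyl (3R,6E)-10-bromo-3,7-dimethyldec-6-enoate; 13 4-bromo-2-(furan-3-ylmethyl)furan
Product: 15 methyl (3R,6E)-10-[5-(furan-3-ylmethyl)furan-3-yl]-3,7-dimethyldec-6-enoate, via alkylzinc bromide 14 (not isolated)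
Conditions: Zn dust, I2 (5 mol%), DMA, 70 °C; then 13, Pd(OAc)2 (2 mol%), SPhos (4 mol%), THF/DMA, 40 °C
Reagents that add atoms: none
Why: Iodine-activated zinc inserts into the primary bromide in the polar amide solvent, and Negishi coupling of the alkylzinc with the electron-rich furyl bromide is promoted by the bulky biarylphosphine ligand; the ester and the trisubstituted alkene are spectators.

Step 9
Reactants: 15 methyl (3R,6E)-10-[5-(furan-3-ylmethyl)furan-3-yl]-3,7-dimethyldec-6-enoate
Product: 16 (3R,6E)-10-[5-(furan-3-ylmethyl)furan-3-yl]-N-methoxy-N,3,7-trimethyldec-6-enamide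
Conditions: MeNH(OMe)·HCl, i-PrMgCl, THF, −20 → 0 °C
Reagents that add atoms: N,O-dimethylhydroxylamine hydrochloride, CNOC.Cl
Why: Direct aminolysis of the methyl ester by the magnesium amide of N,O-dimethylhydroxylamine gives the Weinreb amide; the stereocentre is β to the carbonyl and cannot epimerise.

Step 10
Reactants: 16 (3R,6E)-10-[5-(furan-3-ylmethyl)furan-3-yl]-N-methoxy-N,3,7-trimethyldec-6-enamide; 17 1-propynylmagnesium bromide
Product: 18 (6R,9E)-13-[5-(furan-3-ylmethyl)furan-3-yl]-6,10-dimethyltridec-9-en-2-yn-4-one
Conditions: THF, −20 → 0 °C; cold 1 M HCl quench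
Reagents that add atoms: none
Why: Weinreb ketone synthesis, in which the magnesium-chelated tetrahedral intermediate survives until the acidic quench so the alkynyl Grignard adds only once; the cold acid work-up keeps the liberated amine from adding to the ynone.

Step 11
Reactants: 18 (6R,9E)-13-[5-(furan-3-ylmethyl)furan-3-yl]-6,10-dimethyltridec-9-en-2-yn-4-one
Product: 19 (4R,6R,9E)-13-[5-(furan-3-ylmethyl)furan-3-yl]-6,10-dimethyltridec-9-en-2-yn-4-ol
Conditions: Ru[(R,R)-TsDPEN](p-cymene) (1 mol%), i-PrOH, 25 °C
Reagents that add atoms: none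
Why: Noyori asymmetric transfer hydrogenation of an alkynyl ketone, in which the Ru–H/N–H pair delivers hydrogen through a six-membered transition state with the alkyne next to the arene ligand, so the (R,R) catalyst should set 4R by catalyst control (by analogy with simple alkynyl ketones) without reducing the alkyne, the alkene or the furans.

Step 12
Reactants: 19 (4R,6R,9E)-13-[5-(furan-3-ylmethyl)furan-3-yl]-6,10-dimethyltridec-9-en-2-yn-4-ol
Product: 20 (2Z,4R,6R,9E)-13-[5-(furan-3-ylmethyl)furan-3-yl]-6,10-dimethyltrideca-2,9-dien-4-ol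
Conditions: H2 (1 atm), Pd/CaCO3 poisoned with Pb(OAc)2 (Lindlar catalyst), quinoline, EtOAc, 25 °C
Reagents that add atoms: none
Why: Lindlar semi-hydrogenation adds hydrogen syn on the poisoned palladium surface and stops at the Z alkene, while the trisubstituted alkene and the furans are not hydrogenated.

Step 13
Reactants: 20 (2Z,4R,6R,9E)-13-[5-(furan-3-ylmethyl)furan-3-yl]-6,10-dimethyltrideca-2,9-dien-4-ol
Product: 21 (1R,3R,6E)-10-[5-(furan-3-ylmethyl)furan-3-yl]-3,7-dimethyl-1-[(2S,3R)-3-methyloxiran-2-yl]dec-6-en-1-ol
Conditions: Ti(OiPr)4 (1.1 equiv), t-BuOOH (decane), 4 Å MS, CH2Cl2, −20 °C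
Reagents that add atoms: tert-butyl hydroperoxide, CC(C)(C)OO
Why: Hydroxyl-directed epoxidation by a titanium alkylperoxide, in which 1,3-allylic strain from the Z methyl holds the C4–H in the alkene plane so oxygen is delivered to the face syn to the hydroxyl, should give mainly the syn (threo) cis-epoxy alcohol with both new centres set by C4; the undirected alkene and furans stay intact and the minor diastereomer is removed by chromatography.

Step 14
Reactants: 21 (1R,3R,6E)-10-[5-(furan-3-ylmethyl)furan-3-yl]-3,7-dimethyl-1-[(2S,3R)-3-methyloxiran-2-yl]dec-6-en-1-ol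
Product: 22 (2S,3S,4R,6R,9E)-2-chloro-13-[5-(furan-3-ylmethyl)furan-3-yl]-6,10-dimethyltridec-9-ene-3,4-diol
Conditions: TiCl(OiPr)3 (1.5 equiv), CH2Cl2, 0 °C → rt; aq. tartaric acid work-up
Reagents that add atoms: chlorotitanium triisopropoxide, CC(C)O[Ti](Cl)(OC(C)C)OC(C)C
Why: Titanium-mediated opening of a 2,3-epoxy alcohol, in which the alkoxide-bound titanium activates the epoxide and chloride attacks the distal, less hindered carbon C2 with inversion (2S) while the C3–O bond is retained (3S), fixes the chlorine position before any carbonyl is present.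

Step 15
Reactants: 22 (2S,3S,4R,6R,9E)-2-chloro-13-[5-(furan-3-ylmethyl)furan-3-yl]-6,10-dimethyltridec-9-ene-3,4-diol
Product: 23 (2S,3S,6R,9E)-2-chloro-13-[5-(furan-3-ylmethyl)furan-3-yl]-3-hydroxy-6,10-dimethyltridec-9-en-4-one
Conditions: IBX (1.1 equiv), DMSO, 25 °C
Reagents that add atoms: none
Why: IBX oxidises vicinal diols to α-hydroxy ketones without C–C cleavage, and because the C4 carbinol is both less hindered and more electron-rich than C3–OH (which is flanked by the C–Cl carbon), oxidation should occur at C4 and stop at the ketol, leaving C2 and C3 unchanged.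

Compound list
1 | dimethyl 3-methylpentanedioate | COC(=O)CC(C)CC(=O)OC | starting material
2 | (3R)-5-methoxy-3-methyl-5-oxopentanoic acid | COC(=O)C[C@H](C)CC(=O)O | intermediate
3 | methyl (3R)-5-hydroxy-3-methylpentanoate | COC(=O)C[C@H](C)CCO | intermediate
4 | methyl (3S)-5-iodo-3-methylpentanoate | COC(=O)C[C@H](C)CCI | intermediate
5 | 5-bromopent-1-yne | C#CCCCBr | starting material
6 | [(1E)-5-bromo-2-methylpent-1-en-1-yl]dimethylalane | C/C(=C\[Al](C)C)CCCBr | intermediate
7 | (1E)-5-bromo-1-iodo-2-methylpent-1-ene | C/C(=C\I)CCCBr | intermediate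
8 | [(3S)-5-methoxy-3-methyl-5-oxopentyl]zinc iodide | COC(=O)C[C@H](C)CC[Zn]I | intermediate
9 | methyl (3R,6E)-10-bromo-3,7-dimethyldec-6-enoate | COC(=O)C[C@H](C)CC/C=C(\C)CCCBr | intermediate
10 | 4-bromofuran-2-carbaldehyde | O=Cc1cc(Br)co1 | starting material
11 | furan-3-ylboronic acid | OB(O)c1ccoc1 | starting material
12 | (4-bromofuran-2-yl)(furan-3-yl)methanol (racemic) | OC(c1cc(Br)co1)c1ccoc1 | intermediate
13 | 4-bromo-2-(furan-3-ylmethyl)furan | Brc1coc(Cc2ccoc2)c1 | intermediate
14 | [(4E,8R)-10-methoxy-4,8-dimethyl-10-oxodec-4-en-1-yl]zinc bromide | COC(=O)C[C@H](C)CC/C=C(\C)CCC[Zn]Br | intermediate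
15 | methyl (3R,6E)-10-[5-(furan-3-ylmethyl)furan-3-yl]-3,7-dimethyldec-6-enoate | COC(=O)C[C@H](C)CC/C=C(\C)CCCc1coc(Cc2ccoc2)c1 | intermediate
16 | (3R,6E)-10-[5-(furan-3-ylmethyl)furan-3-yl]-N-methoxy-N,3,7-trimethyldec-6-enamide | CON(C)C(=O)C[C@H](C)CC/C=C(\C)CCCc1coc(Cc2ccoc2)c1 | intermediate
17 | 1-propynylmagnesium bromide | CC#C[Mg]Br | starting material
18 | (6R,9E)-13-[5-(furan-3-ylmethyl)furan-3-yl]-6,10-dimethyltridec-9-en-2-yn-4-one | CC#CC(=O)C[C@H](C)CC/C=C(\C)CCCc1coc(Cc2ccoc2)c1 | intermediate
19 | (4R,6R,9E)-13-[5-(furan-3-ylmethyl)furan-3-yl]-6,10-dimethyltridec-9-en-2-yn-4-ol | CC#C[C@H](O)C[C@H](C)CC/C=C(\C)CCCc1coc(Cc2ccoc2)c1 | intermediate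
20 | (2Z,4R,6R,9E)-13-[5-(furan-3-ylmethyl)furan-3-yl]-6,10-dimethyltrideca-2,9-dien-4-ol | C/C=C\[C@H](O)C[C@H](C)CC/C=C(\C)CCCc1coc(Cc2ccoc2)c1 | intermediate
21 | (1R,3R,6E)-10-[5-(furan-3-ylmethyl)furan-3-yl]-3,7-dimethyl-1-[(2S,3R)-3-methyloxiran-2-yl]dec-6-en-1-ol | C[C@H]1O[C@H]1[C@H](O)C[C@H](C)CC/C=C(\C)CCCc2coc(Cc3ccoc3)c2 | intermediate
22 | (2S,3S,4R,6R,9E)-2-chloro-13-[5-(furan-3-ylmethyl)furan-3-yl]-6,10-dimethyltridec-9-ene-3,4-diol | C[C@H](Cl)[C@@H](O)[C@H](O)C[C@H](C)CC/C=C(\C)CCCc1coc(Cc2ccoc2)c1 | intermediate
23 | (2S,3S,6R,9E)-2-chloro-13-[5-(furan-3-ylmethyl)furan-3-yl]-3-hydroxy-6,10-dimethyltridec-9-en-4-one | C/C(=C\CC[C@@H](C)CC(=O)[C@H](O)[C@H](C)Cl)CCCc1coc(Cc2ccoc2)c1 | target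

Total step count: 15. Longest linear sequence: 12 steps (1, 2, 3, 5, 8, then 9 to 15).

Steps most likely to fail

Step 15. The diol oxidation may lose site selectivity, with oxidation at the C3 carbinol or over-oxidation to the 3,4-dione. The fallback sets out from 22 and comes back at 23 by differentiating the two hydroxyls with protecting groups. The less hindered C4 hydroxyl is acetylated (AcCl, 2,4,6-collidine, CH2Cl2, −78 °C) to the C4 monoacetate F1. The C3 hydroxyl is silylated (TESOTf, 2,6-lutidine) to the acetate silyl ether F2. The acetate is removed reductively (DIBAL-H, CH2Cl2, −78 °C) to the C3-silylated C4 alcohol F3. The only free hydroxyl is oxidised with Dess–Martin periodinane (NaHCO3 buffer) to the α-silyloxy ketone F4. The silyl ether is then cleaved with pyridine-buffered HF·pyridine in THF to give 23.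

Step 14. Chloride may be delivered to the wrong epoxide carbon (C3), or the titanium chloride may degrade the acid-sensitive furan rings. The fallback sets out from 21 and comes back at 22 without a metal chloride. The C4 hydroxyl is capped (TESCl, imidazole) as the silyl ether F5. The epoxide is opened with acetyl chloride under catalytic Bu4NCl, where acylation of the epoxide oxygen is followed by chloride attack with inversion at C2, the carbon remote from the silyloxy-bearing centre, to give the chloro acetate F6. Both groups are then stripped in one pot (DIBAL-H at −78 °C, then aqueous HCl/THF work-up) to return 22.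

Step 7. Cationic oligomerisation, by Friedel–Crafts attack of a furan ring on the carbinol-derived cation, may outrun hydride transfer. The fallback sets out from 10 and comes back at 13, bypassing 12 and all acid. Aldehyde 10 is condensed with p-toluenesulfonyl hydrazide (MeOH, rt) to the tosylhydrazone F7. F7 is heated with 11 and K2CO3 in 1,4-dioxane at 110 °C in a metal-free reductive coupling of a tosylhydrazone with a boronic acid (diazo compound, boronate, 1,2-shift, protodeboronation) to give 13 directly.

Further compounds
F1 | step 15 | C4 monoacetate of chlorodiol 22 (C3–OH free) | C[C@H](Cl)[C@@H](O)[C@H](OC(C)=O)C[C@H](C)CC/C=C(\C)CCCc1coc(Cc2ccoc2)c1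
F2 | step 15 | C3 triethylsilyl ether of the C4 acetate of 22 | C[C@H](Cl)[C@@H](O[Si](CC)(CC)CC)[C@H](OC(C)=O)C[C@H](C)CC/C=C(\C)CCCc1coc(Cc2ccoc2)c1
F3 | step 15 | C3 triethylsilyl ether of 22 (C4–OH free) | C[C@H](Cl)[C@@H](O[Si](CC)(CC)CC)[C@H](O)C[C@H](C)CC/C=C(\C)CCCc1coc(Cc2ccoc2)c1
F4 | step 15 | C3 triethylsilyl ether of target 23 (α-silyloxy ketone) | C[C@H](Cl)[C@@H](O[Si](CC)(CC)CC)C(=O)C[C@H](C)CC/C=C(\C)CCCc1coc(Cc2ccoc2)c1
F5 | step 14 | C4 triethylsilyl ether of epoxy alcohol 21 | C[C@H]1O[C@H]1[C@H](O[Si](CC)(CC)CC)C[C@H](C)CC/C=C(\C)CCCc2coc(Cc3ccoc3)c2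
F6 | step 14 | 3-O-acetyl-4-O-triethylsilyl derivative of chlorodiol 22 | C[C@H](Cl)[C@@H](OC(C)=O)[C@H](O[Si](CC)(CC)CC)C[C@H](C)CC/C=C(\C)CCCc1coc(Cc2ccoc2)c1
F7 | step 7 | N'-[(E)-(4-bromofuran-2-yl)methylidene]-4-methylbenzenesulfonohydrazide | Cc1ccc(cc1)S(=O)(=O)N/N=C/c1cc(Br)co1
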